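**Plan**

- Cuts: (a) the acetate and the diterpenoyl–glycerol ester bonds, back to the decalin acid and (R)-solketal; (b) the C5–side-chain bond, back to the enol triflate of a C5 ketone and an alkylzinc; (c) the C4a–CH3 bond, back to a cyclopropane on a C4=C4a alkene; (d) C1–C8a and C2–C3 of ring A, a [4+2] disconnection.
- Enabling feature (decalin locants: C1 carboxyl carbon, C2 methyl, C4a and C8a angular methyls, C5 side chain, C5=C6; ring A = C1, C2, C3, C4, C4a, C8a; ring B = C4a, C5, C6, C7, C8, C8a): in ring A the methylated C8a, the carboxylated C1 and the methylated C2 follow one another, and C4a borders C5 of ring B. Ring A is therefore the cyclohexene that a ring B vinylcyclohexene (C8a=C4a–C4=C3, oxygen at C5) forms with a butenolide laid across C1 and C2.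
- Forward order: ring B is bought as 3-methylcyclohex-2-enone and turned into the silyloxy diene; ring A closes in the Diels–Alder reaction; the C4a methyl follows by directed cyclopropanation and hydrogenolysis; the lactone is opened to the C2 methyl and the C1 ester; the side chain is joined by Negishi coupling; the glycerol unit comes last.
- Stereochemistry: a CBS reduction sets C5; C5 steers the diene face (C8a) and endo addition of the Z-locked dienophile sets C1 and C2; the C5 hydroxyl delivers the C4a carbon cis to the C8a methyl; C1 is then inverted by thermodynamic ester epimerisation; the glycerol centre is carried in from (R)-solketal.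

Key step: step 5

Numbering: the decalin locants above are used for all bicyclic and tricyclic intermediates; α is the face of the C8a methyl, β the opposite face.
Assumption: in the CBS reduction the 2-iodoalkenyl flank acts as the large substituent (as in 2-halocycloalkenones), so the (R)-catalyst should give the (S)-alcohol.

**Route**

Step 1
Reactants: 1 3-methylcyclohex-2-en-1-one
Product: 2 2-iodo-3-methylcyclohex-2-en-1-one
Conditions: I2, pyridine/CH2Cl2 (1:1), 0 °C → rt
Reagents that add atoms: iodine, II
Why: α-Iodination of the enone by pyridine conjugate addition, iodination of the enolate and elimination should give the 2-iodoenone; no stereocentre is formed.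

Step 2
Reactants: 2 2-iodo-3-methylcyclohex-2-en-1-one
Product: 3 (S)-2-iodo-3-methylcyclohex-2-en-1-ol
Conditions: (R)-2-methyl-CBS-oxazaborolidine (15 mol%), BH3·SMe2, THF, −20 °C; MeOH quench
Reagents that add atoms: none
Why: Corey–Bakshi–Shibata reduction: the oxazaborolidine–borane complex binds the carbonyl anti to the bulkier iodoalkenyl flank and delivers hydride to one face (1,2-reduction), which should set the (S)-carbinol that becomes C5.

Step 3
Reactants: 3 (S)-2-iodo-3-methylcyclohex-2-en-1-ol
Product: 4 (S)-tert-butyl[(2-iodo-3-methylcyclohex-2-en-1-yl)oxy]dimethylsilane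
Conditions: TBSCl, imidazole, DMF, rt
Reagents that add atoms: tert-butyldimethylsilyl chloride, CC(C)(C)[Si](C)(C)Cl
Why: Imidazole-mediated silylation of a secondary allylic alcohol; the stereocentre is not touched.

Step 4
Reactants: 4 (S)-tert-butyl[(2-iodo-3-methylcyclohex-2-en-1-yl)oxy]dimethylsilane
Product: 5 (S)-tert-butyldimethyl[(3-methyl-2-vinylcyclohex-2-en-1-yl)oxy]silane
Conditions: CH2=CHSnBu3, Pd(PPh3)4 (5 mol%), CuI (10 mol%), DMF, 60 °C
Reagents that add atoms: tributyl(vinyl)stannane, C=C[Sn](CCCC)(CCCC)CCCC
Why: Stille coupling (oxidative addition of the C–I bond to zerovalent palladium, CuI-assisted transmetallation, reductive elimination) should install the vinyl group and complete the diene without touching the carbinol centre.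

Step 5
Reactants: 5 (S)-tert-butyldimethyl[(3-methyl-2-vinylcyclohex-2-en-1-yl)oxy]silane; 6 furan-2(5H)-one
Product: 7 tricyclic cis-lactone (3aR,6S,9aR,9bR)-6-[(tert-butyldimethylsilyl)oxy]-9a-methyl-3a,4,6,7,8,9,9a,9b-octahydronaphtho[1,2-c]furan-1(3H)-one
Conditions: Me2AlCl (1.5 equiv), CH2Cl2, −40 → 0 °C
Reagents that add atoms: none
Why: Me2AlCl complexes the lactone carbonyl of 6 and the s-cis diene C8a=C4a–C4=C3 of 5 adds across the butenolide C=C in a concerted, asynchronous [4+2] cycloaddition, the free vinyl terminus C3 bonding to the lactone β-carbon (C2) ahead of the bond from the methyl-bearing C8a to the α-carbon (C1); the closest known reaction type is the Lewis-acid-promoted Diels–Alder reaction of 1-methyl-2-vinylcyclohexenes with cyclic dienophiles. Ring A (C1, C2, C3, C4, C4a, C8a) closes by this intermolecular six-membered cycloaddition, both new σ-bonds forming suprafacially and leaving the C4=C4a alkene. The regiochemistry follows from the polarisation of the partners: the alkyl-substituted diene is most nucleophilic at C3 and positive charge builds up at the tertiary C8a, which the enolate-like α-carbon then captures. C8a is controlled by the C5 stereocentre, whose silyloxy group sits pseudoaxial (allylic strain with the vinyl group) and blocks its own face, so bonding should occur anti to it and the C8a methyl should end up cis to the C5 oxygen. C1 and C2 are controlled by the ring-locked Z geometry of the dienophile (cis to each other) and by the endo transition state, which places both lactone carbons trans to the C8a methyl. The step therefore needs one regiochemistry, anti facial selectivity and endo selectivity, secured respectively by the diene substitution pattern, the CBS-derived C5 centre and carbonyl–diene secondary overlap reinforced by the Lewis acid.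

Step 6
Reactants: 7 tricyclic cis-lactone silyl ether
Product: 8 (3aR,6S,9aR,9bR)-6-hydroxy-9a-methyl-3a,4,6,7,8,9,9a,9b-octahydronaphtho[1,2-c]furan-1(3H)-one
Conditions: Bu4NF, THF, 0 °C → rt
Reagents that add atoms: none
Why: Fluoride-induced Si–O cleavage (desilylation) should free the C5 allylic alcohol while the cis-fused lactone, already the stable ring fusion, stays intact.

Step 7
Reactants: 8 allylic alcohol lactone
Product: 9 cyclopropane-fused lactone (CH2 bridging C4 and C4a on the α face)
Conditions: Et2Zn, CH2I2, CH2Cl2, 0 °C → rt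
Reagents that add atoms: diiodomethane, ICI
Why: Hydroxyl-directed Simmons–Smith cyclopropanation: the zinc alkoxide of the pseudoaxial C5 hydroxyl should deliver the CH2 to the C4=C4a face it occupies, which is the face of the C8a methyl, so the new C4a–C bond is set cis to that methyl.

Step 8
Reactants: 9 cyclopropane-fused lactone
Product: 10 (3aR,5aS,6S,9aR,9bR)-6-hydroxy-5a,9a-dimethyldecahydronaphtho[1,2-c]furan-1(3H)-one
Conditions: H2 (3 atm), PtO2, AcOH, rt
Reagents that add atoms: none
Why: Strain-releasing catalytic hydrogenolysis of the cyclopropane should cleave the least hindered bond, C4–CH2 (opposite the quaternary C4a), turning the bridge into the C4a methyl with the configuration fixed in step 7.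

Step 9
Reactants: 10 hydroxy lactone with both angular methyls
Product: 12 methyl (1R,2R,4aS,5S,8aR)-5-hydroxy-4a,8a-dimethyl-2-[(phenylselanyl)methyl]decahydronaphthalene-1-carboxylate, via sodium selenocarboxylate 11 (not isolated)
Conditions: (PhSe)2, NaBH4, DMF, rt → 110 °C; then MeI, rt
Reagents that add atoms: diphenyl diselenide, c1ccc(cc1)[Se][Se]c1ccccc1; iodomethane, CI
Why: The soft, weakly basic benzeneselenolate should open the γ-lactone by SN2 attack at its primary O–CH2 carbon (alkyl–oxygen cleavage), and the carboxylate is O-methylated in the same flask, so C1 and C2 keep their configuration.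

Step 10
Reactants: 12 hydroxy seleno ester
Product: 13 methyl (1R,2R,4aS,5S,8aR)-5-hydroxy-2,4a,8a-trimethyldecahydronaphthalene-1-carboxylate
Conditions: Bu3SnH, AIBN, toluene, 90 °C
Reagents that add atoms: none
Why: Radical chain reduction of the primary C–Se bond by Bu3SnH should convert CH2SePh into the C2 methyl without touching any stereocentre.

Step 11
Reactants: 13 hydroxy ester
Product: 14 methyl (1R,2R,4aS,8aR)-2,4a,8a-trimethyl-5-oxodecahydronaphthalene-1-carboxylate
Conditions: Dess–Martin periodinane, CH2Cl2, rt
Reagents that add atoms: none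
Why: Dess–Martin oxidation of the hindered secondary alcohol gives the C5 ketone; it is placed before the epimerisation so that the C5 oxygen cannot lactonise onto the C1 ester.

Step 12
Reactants: 14 cis keto ester
Product: 15 methyl (1S,2R,4aS,8aR)-2,4a,8a-trimethyl-5-oxodecahydronaphthalene-1-carboxylate
Conditions: NaOMe, MeOH, reflux
Reagents that add atoms: none
Why: Thermodynamic epimerisation through the ester enolate: the C1 epimer with the ester trans to the C2 methyl (both equatorial on ring A of the cis-decalin) should dominate over the cis isomer, which must put one of the two groups axial, and this is the target configuration at C1.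

Step 13
Reactants: 15 trans keto ester
Product: 17 methyl (1S,2R,4aS,8aR)-2,4a,8a-trimethyl-5-{[(trifluoromethyl)sulfonyl]oxy}-1,2,3,4,4a,7,8,8a-octahydronaphthalene-1-carboxylate, via potassium enolate 16 (not isolated)
Conditions: KN(SiMe3)2, THF, −78 °C; then PhNTf2, −78 → 0 °C
Reagents that add atoms: N-phenylbis(trifluoromethanesulfonimide), O=S(=O)(N(c1ccccc1)S(=O)(=O)C(F)(F)F)C(F)(F)F
Why: Enolisation can only go toward C6 because C4a is quaternary, and O-sulfonylation of the enolate should give the C5=C6 enol triflate regiospecifically, the hindered and far less acidic C1–H staying in place at −78 °C.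

Step 14
Reactants: 18 5-bromo-2-methylpent-2-ene
Product: 19 (4-methylpent-3-en-1-yl)zinc bromide
Conditions: Zn dust (activated with BrCH2CH2Br, Me3SiCl), LiCl, THF, 50 °C
Reagents that add atoms: zinc, [Zn]
Why: LiCl-assisted direct insertion of zinc into the primary C–Br bond should give the alkylzinc bromide as a titratable THF solution, the trisubstituted alkene being inert.

Step 15
Reactants: 17 enol triflate; 19 (4-methylpent-3-en-1-yl)zinc bromide
Product: 20 methyl (1S,2R,4aR,8aR)-2,4a,8a-trimethyl-5-(4-methylpent-3-en-1-yl)-1,2,3,4,4a,7,8,8a-octahydronaphthalene-1-carboxylate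
Conditions: PdCl2(dppf) (5 mol%), THF/NMP, 50 °C
Reagents that add atoms: none
Why: Negishi sp2–sp3 cross-coupling (oxidative addition of the C–OTf bond to zerovalent palladium formed in situ, transmetallation from zinc, reductive elimination accelerated by the wide bite angle of dppf over β-hydride elimination) should form the C5–side-chain bond; the ester tolerates the organozinc.

Step 16
Reactants: 20 methyl ester
Product: 22 (1S,2R,4aR,8aR)-2,4a,8a-trimethyl-5-(4-methylpent-3-en-1-yl)-1,2,3,4,4a,7,8,8a-octahydronaphthalene-1-carboxylic acid, via sodium carboxylate 21 (not isolated)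
Conditions: NaSEt, DMF, 100 °C; then 1 M HCl
Reagents that add atoms: none
Why: SN2 demethylation by thiolate at the ester methyl avoids the shielded acyl carbon, and C1 cannot drift because it already holds its thermodynamic configuration.

Step 17
Reactants: 22 carboxylic acid; 23 (R)-solketal, [(4R)-2,2-dimethyl-1,3-dioxolan-4-yl]methanol
Product: 24 [(4S)-2,2-dimethyl-1,3-dioxolan-4-yl]methyl (1S,2R,4aR,8aR)-2,4a,8a-trimethyl-5-(4-methylpent-3-en-1-yl)-1,2,3,4,4a,7,8,8a-octahydronaphthalene-1-carboxylate
Conditions: PPh3, DIAD, THF, 0 °C → rt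
Reagents that add atoms: none
Why: Mitsunobu esterification: the carboxylate attacks the primary alkoxyphosphonium carbon of solketal, so the hindered acyl carbon is never the electrophile and the dioxolane stereocentre is not involved (its descriptor changes only through priorities).

Step 18
Reactants: 24 acetonide ester
Product: 25 (2S)-2,3-dihydroxypropyl (1S,2R,4aR,8aR)-2,4a,8a-trimethyl-5-(4-methylpent-3-en-1-yl)-1,2,3,4,4a,7,8,8a-octahydronaphthalene-1-carboxylate
Conditions: AcOH/H2O (4:1), 45 °C
Reagents that add atoms: none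
Why: Mild acid-catalysed acetal hydrolysis should free the 1,2-diol; the hindered acyl group is not expected to migrate and the trisubstituted alkenes tolerate dilute acetic acid.

Step 19
Reactants: 25 diol ester
Product: 26 (2S)-3-(acetyloxy)-2-hydroxypropyl (1S,2R,4aR,8aR)-2,4a,8a-trimethyl-5-(4-methylpent-3-en-1-yl)-1,2,3,4,4a,7,8,8a-octahydronaphthalene-1-carboxylate (CNP0146255.1)
Conditions: AcCl (1.05 equiv), 2,4,6-collidine, CH2Cl2, −78 °C
Reagents that add atoms: acetyl chloride, CC(=O)Cl
Why: Kinetically selective acylation of the primary over the secondary hydroxyl with acetyl chloride and a hindered pyridine base at low temperature should give the 1,3-diacylglycerol, which is the target.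

**Compound list**

1 | 3-methylcyclohex-2-en-1-one | CC1=CC(=O)CCC1 | starting material
2 | 2-iodo-3-methylcyclohex-2-en-1-one | CC1=C(I)C(=O)CCC1 | intermediate
3 | (S)-2-iodo-3-methylcyclohex-2-en-1-ol | IC1=C(C)CCC[C@@H]1O | intermediate
4 | (S)-tert-butyl[(2-iodo-3-methylcyclohex-2-en-1-yl)oxy]dimethylsilane | IC1=C(C)CCC[C@@H]1O[Si](C)(C)C(C)(C)C | intermediate
5 | (S)-tert-butyldimethyl[(3-methyl-2-vinylcyclohex-2-en-1-yl)oxy]silane | C=CC1=C(C)CCC[C@@H]1O[Si](C)(C)C(C)(C)C | intermediate
6 | furan-2(5H)-one | O=C1OCC=C1 | starting material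
7 | (3aR,6S,9aR,9bR)-6-[(tert-butyldimethylsilyl)oxy]-9a-methyl-3a,4,6,7,8,9,9a,9b-octahydronaphtho[1,2-c]furan-1(3H)-one (lactone C=O on C1 and OCH2 on C2, both β; C4=C4a; C5 silyloxy and C8a methyl α) | O=C1OC[C@@H]2CC=C3[C@@H](O[Si](C)(C)C(C)(C)C)CCC[C@]3(C)[C@H]12 | intermediate
8 | (3aR,6S,9aR,9bR)-6-hydroxy-9a-methyl-3a,4,6,7,8,9,9a,9b-octahydronaphtho[1,2-c]furan-1(3H)-one | O=C1OC[C@@H]2CC=C3[C@@H](O)CCC[C@]3(C)[C@H]12 | intermediate
9 | cyclopropane-fused lactone: 8 with a CH2 bridge between C4 and C4a on the α face, cis to the C5 hydroxyl and the C8a methyl | O=C1OC[C@@H]2C[C@H]3C[C@]34[C@@H](O)CCC[C@]4(C)[C@H]12 | intermediate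
10 | (3aR,5aS,6S,9aR,9bR)-6-hydroxy-5a,9a-dimethyldecahydronaphtho[1,2-c]furan-1(3H)-one (C4a and C8a methyls both α) | O=C1OC[C@@H]2CC[C@]3(C)[C@@H](O)CCC[C@]3(C)[C@H]12 | intermediate
11 | sodium (1R,2R,4aS,5S,8aR)-5-hydroxy-4a,8a-dimethyl-2-[(phenylselanyl)methyl]decahydronaphthalene-1-carboxylate | [Na+].[O-]C(=O)[C@@H]1[C@H](C[Se]c2ccccc2)CC[C@]3(C)[C@@H](O)CCC[C@]13C | intermediate (not isolated)
12 | methyl (1R,2R,4aS,5S,8aR)-5-hydroxy-4a,8a-dimethyl-2-[(phenylselanyl)methyl]decahydronaphthalene-1-carboxylate | COC(=O)[C@@H]1[C@H](C[Se]c2ccccc2)CC[C@]3(C)[C@@H](O)CCC[C@]13C | intermediate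
13 | methyl (1R,2R,4aS,5S,8aR)-5-hydroxy-2,4a,8a-trimethyldecahydronaphthalene-1-carboxylate | COC(=O)[C@@H]1[C@H](C)CC[C@]2(C)[C@@H](O)CCC[C@]12C | intermediate
14 | methyl (1R,2R,4aS,8aR)-2,4a,8a-trimethyl-5-oxodecahydronaphthalene-1-carboxylate (C1 ester cis to C2 methyl) | COC(=O)[C@@H]1[C@H](C)CC[C@]2(C)C(=O)CCC[C@]12C | intermediate
15 | methyl (1S,2R,4aS,8aR)-2,4a,8a-trimethyl-5-oxodecahydronaphthalene-1-carboxylate (C1 ester trans to C2 methyl) | COC(=O)[C@H]1[C@H](C)CC[C@]2(C)C(=O)CCC[C@]12C | intermediate
16 | potassium C5–C6 enolate of 15 | COC(=O)[C@H]1[C@H](C)CC[C@]2(C)C([O-])=CCC[C@]12C.[K+] | intermediate (not isolated)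
17 | methyl (1S,2R,4aS,8aR)-2,4a,8a-trimethyl-5-{[(trifluoromethyl)sulfonyl]oxy}-1,2,3,4,4a,7,8,8a-octahydronaphthalene-1-carboxylate | COC(=O)[C@H]1[C@H](C)CC[C@]2(C)C(OS(=O)(=O)C(F)(F)F)=CCC[C@]12C | intermediate
18 | 5-bromo-2-methylpent-2-ene | CC(C)=CCCBr | starting material
19 | (4-methylpent-3-en-1-yl)zinc bromide (THF solution) | CC(C)=CCC[Zn]Br | intermediate
20 | methyl (1S,2R,4aR,8aR)-2,4a,8a-trimethyl-5-(4-methylpent-3-en-1-yl)-1,2,3,4,4a,7,8,8a-octahydronaphthalene-1-carboxylate | COC(=O)[C@H]1[C@H](C)CC[C@]2(C)C(CCC=C(C)C)=CCC[C@]12C | intermediate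
21 | sodium (1S,2R,4aR,8aR)-2,4a,8a-trimethyl-5-(4-methylpent-3-en-1-yl)-1,2,3,4,4a,7,8,8a-octahydronaphthalene-1-carboxylate | [Na+].[O-]C(=O)[C@H]1[C@H](C)CC[C@]2(C)C(CCC=C(C)C)=CCC[C@]12C | intermediate (not isolated)
22 | (1S,2R,4aR,8aR)-2,4a,8a-trimethyl-5-(4-methylpent-3-en-1-yl)-1,2,3,4,4a,7,8,8a-octahydronaphthalene-1-carboxylic acid | OC(=O)[C@H]1[C@H](C)CC[C@]2(C)C(CCC=C(C)C)=CCC[C@]12C | intermediate
23 | (R)-solketal, [(4R)-2,2-dimethyl-1,3-dioxolan-4-yl]methanol | CC1(C)OC[C@@H](CO)O1 | starting material
24 | [(4S)-2,2-dimethyl-1,3-dioxolan-4-yl]methyl (1S,2R,4aR,8aR)-2,4a,8a-trimethyl-5-(4-methylpent-3-en-1-yl)-1,2,3,4,4a,7,8,8a-octahydronaphthalene-1-carboxylate | CC1(C)OC[C@@H](COC(=O)[C@H]2[C@H](C)CC[C@]3(C)C(CCC=C(C)C)=CCC[C@]23C)O1 | intermediate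
25 | (2S)-2,3-dihydroxypropyl (1S,2R,4aR,8aR)-2,4a,8a-trimethyl-5-(4-methylpent-3-en-1-yl)-1,2,3,4,4a,7,8,8a-octahydronaphthalene-1-carboxylate | OC[C@H](O)COC(=O)[C@H]1[C@H](C)CC[C@]2(C)C(CCC=C(C)C)=CCC[C@]12C | intermediate
26 | (2S)-3-(acetyloxy)-2-hydroxypropyl (1S,2R,4aR,8aR)-2,4a,8a-trimethyl-5-(4-methylpent-3-en-1-yl)-1,2,3,4,4a,7,8,8a-octahydronaphthalene-1-carboxylate | CC(=O)OC[C@H](O)COC(=O)[C@H]1[C@H](C)CC[C@]2(C)C(CCC=C(C)C)=CCC[C@]12C | target

**Step count and risks**

Total: 19 steps. Longest linear sequence: 18 steps (steps 1–13 and 15–19, from 1 to 26); step 14 is a one-step side branch.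

Steps most likely to fail:

1. Step 5. The cycloaddition may stall, because a weak dienophile has to bond to a fully substituted diene terminus. The Lewis acid needed to force it may instead ionise or cleave the allylic silyl ether or polymerise the diene, and forcing conditions may erode the facial and endo preferences. Fallback (sets out from 5, returns at 7): 5 is heated with maleic anhydride in toluene at 80 °C without Lewis acid. This far more reactive Z-dienophile should form the same two bonds with the same endo and anti preferences and give the anhydride cycloadduct F1. LiBH(s-Bu)3 in THF at −78 °C should then deliver hydride to the less hindered anhydride carbonyl (the one on C2, remote from the quaternary C8a), and acidic work-up closes the hydroxy acid to lactone 7.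

2. Step 8. Hydrogenolysis may cut a cyclopropane bond other than C4–CH2, or the cyclopropylcarbinol may ring-open or rearrange on the acidic catalyst; the preceding cyclopropanation on the methyl-bearing face may also be sluggish. Fallback (sets out from 8, returns at 10, bypassing 9): 8 is silylated with (bromomethyl)chlorodimethylsilane and Et3N in CH2Cl2 to the (bromomethyl)dimethylsilyl ether F2. Bu3SnH and AIBN in benzene at 80 °C generate the silylmethyl radical, which should cyclise 5-exo onto C4a from the face of the C5 oxygen (the only face the tether reaches); the C4 radical is then reduced, giving the cyclic siloxane F3. Bu4NF in DMF at 70 °C should cleave both the Si–C and the Si–O bond, leaving the C4a methyl and the C5 hydroxyl of 10 (silicon-tethered radical reductive methylation).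

3. Step 12. Removal of the C1 proton, flanked by the quaternary C8a, may be too slow for the equilibration to reach completion, leaving mixtures of C1 epimers. Fallback (sets out from 13, returns at 15): the epimerisation is moved to the aldehyde oxidation level, where the α-proton is far more acidic. LiAlH4 in THF reduces 13 to the diol F4. Dess–Martin periodinane oxidises both hydroxyls to the cis keto aldehyde F5. DBU in CH2Cl2 at rt should equilibrate C1 to the trans keto aldehyde F6. Pinnick oxidation (NaClO2, NaH2PO4, 2-methylbut-2-ene, t-BuOH/H2O) gives the keto acid F7, and Me3SiCHN2 in MeOH/toluene returns the methyl ester 15.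

**Further compounds**

F1 | step 5 | (3aR,6S,9aR,9bR)-6-[(tert-butyldimethylsilyl)oxy]-9a-methyl-3a,4,6,7,8,9,9a,9b-octahydronaphtho[1,2-c]furan-1,3-dione (endo anhydride cycloadduct) | O=C1OC(=O)[C@@H]2CC=C3[C@@H](O[Si](C)(C)C(C)(C)C)CCC[C@]3(C)[C@H]12
F2 | step 8 | (bromomethyl)dimethylsilyl ether of 8 | O=C1OC[C@@H]2CC=C3[C@@H](O[Si](C)(C)CBr)CCC[C@]3(C)[C@H]12
F3 | step 8 | cyclic siloxane with an O–SiMe2–CH2 bridge from the C5 oxygen to C4a on the α face | O=C1OC[C@@H]2CC[C@]34C[Si](C)(C)O[C@H]3CCC[C@]4(C)[C@H]12
F4 | step 12 | diol: decalin with C1 β-hydroxymethyl, C2 β-methyl, C5 α-hydroxyl, C4a and C8a α-methyls | OC[C@@H]1[C@H](C)CC[C@]2(C)[C@@H](O)CCC[C@]12C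
F5 | step 12 | (1R,2R,4aS,8aR)-2,4a,8a-trimethyl-5-oxodecahydronaphthalene-1-carbaldehyde (cis keto aldehyde) | O=C[C@@H]1[C@H](C)CC[C@]2(C)C(=O)CCC[C@]12C
F6 | step 12 | (1S,2R,4aS,8aR)-2,4a,8a-trimethyl-5-oxodecahydronaphthalene-1-carbaldehyde (trans keto aldehyde) | O=C[C@H]1[C@H](C)CC[C@]2(C)C(=O)CCC[C@]12C
F7 | step 12 | (1S,2R,4aS,8aR)-2,4a,8a-trimethyl-5-oxodecahydronaphthalene-1-carboxylic acid | OC(=O)[C@H]1[C@H](C)CC[C@]2(C)C(=O)CCC[C@]12C
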